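# Proposed synthesis of helihumulone by a catalyst-controlled dearomative Claisen rearrangement

## The problem

- Helihumulone (13) is a hexasubstituted cyclohexa-2,4-dienone, the dearomatized form of an acylphloroglucinol. It has oxygen on C1, C3 and C5, a 3-phenylpropanoyl group on C2, a prenyl group on C4, and a methoxy group plus the second prenyl group on the only sp3 ring carbon, C6.
- C6 is the sole stereocenter, quaternary and oxygenated. Its ring neighbours C1 (ketone) and C5 (enol) exchange roles by tautomerism and differ only through the remote C2 acyl and C4 prenyl groups. Nothing in the molecule can relay stereochemistry to C6, so a catalyst must set it on a ring that is otherwise flat.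
- The constitution is a second problem. All six ring carbons are substituted, three by oxygens of similar reactivity, and direct C-prenylation of acylphloroglucinols tends to give O/C and mono/poly mixtures.
- The tertiary methyl ether cannot be made late. The two enols form a vinylogous acid and would be methylated before any tertiary alcohol, so the methoxy group must come in with a building block.
- Sensitive groups: the two trisubstituted alkenes (strong acid closes them onto a neighbouring enol oxygen; they exclude unselective hydrogenation or late electrophilic halogenation) and the acidic β-triketone (binds metals, deacylates by retro-Claisen in hot base).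
- The feature that makes the key step possible is the fragment O=C1–C6–CH2–CH=CMe2. It is a γ,δ-unsaturated ketone, the retron of a Claisen rearrangement. Read backwards, it turns the ring into a 1,2,3,5-tetraoxygenated benzene in which C6 already bears its methoxy group and O1 bears a 1,1-dimethylallyl group.
- O1 stands 1,3 to the carbonyl oxygen of the C2 acyl group. This gives a two-point binding site for a chiral Lewis acid directly at the bond that migrates.

## Retrosynthesis

**13 ⇒ 11.** The two enol O–H bonds are replaced by O–CH3, giving dienone 11. With no acidic OH, 11 can be the product of a Lewis-acid-catalysed step without sequestering the catalyst as a β-diketonate. The methyl groups are the aryl methyl ethers of the starting arene, so no protecting-group steps are spent. Dearomatization itself differentiates the three methoxy groups: the one on C6 becomes an ordinary tertiary alkyl ether, the other two become vinylogous methyl esters. The forward step only needs mild aqueous acid that spares the prenyl groups.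

**11 ⇒ 10.** The C6–CH2 bond is cut by a retro-Claisen, giving the achiral aromatic ether 10, an isomer of 11.
- Cutting C6–O instead (oxidative dearomatization) would require site- and face-selective C–O formation on a symmetric triphenol.
- Cutting C6–CH2 intermolecularly gives no control over which ring carbon is alkylated.
- The [3,3] shift can only reach a carbon ortho to O2'. Of the two, only the methoxy-bearing one is electronically viable.
- Allyl inversion guarantees the linear prenyl group.
- The forward reaction must select one face of the arene carbon C3' and must stay concerted.

**10 ⇒ 9 ⇒ 7 + 8.** The tertiary O–C bond is cut. Tertiary allyl aryl ethers are made reliably through the propargyl ether (copper-catalysed propargylic substitution with 8) and semihydrogenation. Phenol 7 has a single free hydroxyl, exactly the oxygen that becomes O1, so no site selectivity is asked.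

**7 ⇒ 5 + 6 ⇒ 4.** The aryl–prenyl bond is cut. Phenol 4 has one ring C–H, so bromination to 5 and Stille coupling with stannane 6 place the prenyl group unambiguously. This avoids phenolate C-alkylation or acid-mediated Friedel–Crafts prenylation.

**4 ⇒ 1 + 2.** The aryl–acyl bond is cut and one O–CH3 is restored, via ketone 3. Friedel–Crafts acylation of the symmetric arene 1 (two equivalent C–H) with acid chloride 2 is followed in the same flask by AlCl3-mediated loss of the one methoxy group wedged between the new carbonyl and another methoxy group. This single operation differentiates the four oxygens of 1: it frees only the future O1 and leaves the future C6 methoxy group in place.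

## Roads not taken

**Alternative 1:** (the most obvious) Cut the C6–O bond.
- Forward: oxidative dearomatization of the symmetric deoxy compound A1, made from phloroglucinol by acylation and double C-prenylation. Either PhI(OAc)2 (trivalent iodine) in methanol, or hydroxylation to the tertiary alcohol A2 and O-methylation; a chiral aryl iodide or chiral copper–amine/O2 system would have to distinguish the enantiotopic faces of each prenylated carbon.
- Why the chosen plan is better:
  - The double C-prenylation that makes A1 is unselective.
  - The oxidant meets three phenols and three nucleophilic ring carbons. Methanol then attacks a phenoxenium-like species from outside, with no organised contact to the chiral reagent.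
  - A2 cannot be methylated at the tertiary hydroxyl in the presence of two far more acidic enols, and as a free α-ketol it is prone to ring contraction.
  - The chosen plan makes the C6–C bond intramolecularly inside a chelate and carries the methoxy group from the first step.

**Alternative 2:** Cut the same C6–CH2 bond, but between two molecules.
- Forward: enantioselective Tsuji–Trost dearomative prenylation of triol A3 with a prenyl carbonate and a chiral zerovalent-palladium catalyst.
- Why the chosen plan is better:
  - The phenolate offers three oxygens and two ring carbons to an untethered π-prenyl cation.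
  - Attack at the carbon that already bears a prenyl group (gem-diprenyl isomer A4, the usual course in this class), O-alkylation and branched products all compete.
  - The product is an acidic, metal-binding triketone.
  - The Claisen route limits delivery to the carbon ortho to one ether oxygen and needs no free phenol.

**Alternative 3:** Build the ring last.
- Forward: Dieckmann-type cyclization (C2 carbanion onto the ester) of the linear triketo ester A5, whose quaternary α-methoxy center is set beforehand by asymmetric prenylation of an α-methoxy β-keto ester to A6.
- Why the chosen plan is better: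
  - The route is roughly twice as long.
  - Open tri- and tetracarbonyl chains prefer O-cyclization to pyranones or aldol closure.
  - The base needed can cleave the α,α-disubstituted β-keto ester by retro-Claisen.
  - Asymmetric alkylation of acyclic α-alkoxy β-keto esters is not dependable for a center that nothing later can correct.

Key step: step 6

Assumption: helihumulone is treated as the dienol tautomer written in the SMILES (the β-triketone tautomers equilibrate freely; the C6 descriptor R refers to this drawing), and 1,2,3,5-tetramethoxybenzene is taken as a catalogue compound.

Arene locants are primed (C1' bears the acyl group). They map onto the target as C1'→C2, C2'→C1, C3'→C6, C4'→C5, C5'→C4, C6'→C3.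

## Route

Step 1
Reactants: 1 (1,2,3,5-tetramethoxybenzene); 2 (3-phenylpropanoyl chloride)
Product: 4 1-(2-hydroxy-3,4,6-trimethoxyphenyl)-3-phenylpropan-1-one, via tetramethoxy ketone 3 (not isolated)
Conditions: AlCl3 (2.5 equiv, added last), CH2Cl2, 0 → 23 °C; 1 M HCl work-up
Reagents that add atoms: none
Why: Friedel–Crafts acylation at one of the two equivalent C–H positions of 1 gives 3; carbonyl-bound AlCl3 then cleaves the ortho methoxy group squeezed between the acyl group and the C3' methoxy group (out of plane, most basic, strain relieved), a selectivity typical of 2,3,4-trimethoxyaryl ketones, and the resulting aluminium phenoxide chelate shields the C6' methoxy group from a second cleavage.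

Step 2
Reactants: 4 (1-(2-hydroxy-3,4,6-trimethoxyphenyl)-3-phenylpropan-1-one)
Product: 5 1-(3-bromo-6-hydroxy-2,4,5-trimethoxyphenyl)-3-phenylpropan-1-one
Conditions: NBS (1.0 equiv), MeCN, 0 °C
Reagents that add atoms: N-bromosuccinimide, O=C1CCC(=O)N1Br
Why: Electrophilic aromatic bromination at C5', the only ring C–H (para to the phenol, ortho to two methoxy groups); it is done before any prenyl group is present, so no alkene competes for bromine.

Step 3
Reactants: 5 (1-(3-bromo-6-hydroxy-2,4,5-trimethoxyphenyl)-3-phenylpropan-1-one); 6 (tributyl(3-methylbut-2-en-1-yl)stannane)
Product: 7 1-[2-hydroxy-3,4,6-trimethoxy-5-(3-methylbut-2-en-1-yl)phenyl]-3-phenylpropan-1-one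
Conditions: Pd(P(t-Bu)3)2 (5 mol %), CsF (2 equiv), 1,4-dioxane, 80 °C
Reagents that add atoms: none
Why: Stille coupling; the bulky electron-rich phosphine on zerovalent palladium helps oxidative addition of the hindered bromide, fluoride activates the stannane, and reductive elimination at the less substituted allyl terminus should give the linear prenyl arene; the free phenol and ketone are tolerated.

Step 4
Reactants: 7 (1-[2-hydroxy-3,4,6-trimethoxy-5-(3-methylbut-2-en-1-yl)phenyl]-3-phenylpropan-1-one); 8 (3-chloro-3-methylbut-1-yne)
Product: 9 1-[3,4,6-trimethoxy-2-[(2-methylbut-3-yn-2-yl)oxy]-5-(3-methylbut-2-en-1-yl)phenyl]-3-phenylpropan-1-one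
Conditions: DBU, CuCl2·2H2O (1 mol %), MeCN, 0 → 23 °C
Reagents that add atoms: none
Why: Copper-catalysed propargylic substitution (via a copper acetylide/allenylidene of 8), the standard entry to aryl 1,1-dimethylpropargyl ethers, including from chelated ortho-acyl phenols; O2' is the only free hydroxyl, so no site selectivity is required.

Step 5
Reactants: 9 (1-[3,4,6-trimethoxy-2-[(2-methylbut-3-yn-2-yl)oxy]-5-(3-methylbut-2-en-1-yl)phenyl]-3-phenylpropan-1-one)
Product: 10 1-[3,4,6-trimethoxy-2-[(2-methylbut-3-en-2-yl)oxy]-5-(3-methylbut-2-en-1-yl)phenyl]-3-phenylpropan-1-one
Conditions: H2 (1 atm), Pd/CaCO3 poisoned with Pb(OAc)2, quinoline, EtOAc, 0 °C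
Reagents that add atoms: none
Why: Lindlar semihydrogenation of the terminal alkyne stops at the alkene, with the trisubstituted prenyl alkene and the aryl ketone inert; 10 is kept cold and used at once so that no uncatalysed (racemic) rearrangement precedes step 6.

Step 6
Reactants: 10 (1-[3,4,6-trimethoxy-2-[(2-methylbut-3-en-2-yl)oxy]-5-(3-methylbut-2-en-1-yl)phenyl]-3-phenylpropan-1-one)
Product: 11 (6R)-3,5,6-trimethoxy-4,6-bis(3-methylbut-2-en-1-yl)-2-(3-phenylpropanoyl)cyclohexa-2,4-dien-1-one
Conditions: Cu(OTf)2 (10 mol %), (S,S)-t-Bu-box [2,2'-(propane-2,2-diyl)bis((4S)-4-tert-butyl-4,5-dihydrooxazole)] (11 mol %), 4 Å MS, CH2Cl2, −30 → 0 °C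
Reagents that add atoms: none
Why: Proposed new method: the divalent copper–bis(oxazoline) cation is expected to bind the ether oxygen O2' and the acyl carbonyl oxygen of 10 in a six-membered chelate, which polarises the O–CMe2 bond and lets the concerted [3,3] shift (an aromatic Claisen rearrangement through a six-membered transition state; no ring is closed) run far below the thermal temperature. The closest known reaction types are the chiral-Lewis-acid-catalysed enantioselective dearomative Claisen rearrangement of allyl 2-naphthyl ethers with a chelating carbonyl group at C3 and the copper–bis(oxazoline)-catalysed Claisen rearrangement of 2-alkoxycarbonyl allyl vinyl ethers; new here are the monocyclic fully substituted benzene, the tertiary allyl group and the oxygen-bearing migration terminus. C6 is the only new stereocenter and is under catalyst control: coordination makes O2' stereogenic, the tert-butyl groups of the ligand decide which lone pair binds and hence over which face of the ring the dimethylallyl group lies, and that face of C3' is attacked; the allyl terminus is CH2, so no second stereo-element arises. Site selectivity between the two ortho carbons rests on the chelate: C1' is the α-carbon of the metal-bound acyl group and attack there would break the chelate and its conjugation, whereas C3' is ortho or para to all three other ring oxygens, and the para carbon C5' cannot be reached in a concerted shift. Allyl inversion turns the 1,1-dimethylallyl ether into the linear prenyl group. The step needs the concerted shift to outrun heterolysis of the tertiary C–O bond, which low temperature, a non-polar solvent and the bidentate hold on the departing oxygen should secure. The driving force is relief of crowding in the hexasubstituted arene, the more substituted alkene, and two vinylogous esters conjugated to the new C1 carbonyl. The (S,S) ligand is written for definiteness; the (R,R) ligand is equally available, so the sense of induction can be matched to (R) once it is determined.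

Step 7
Reactants: 11 ((6R)-3,5,6-trimethoxy-4,6-bis(3-methylbut-2-en-1-yl)-2-(3-phenylpropanoyl)cyclohexa-2,4-dien-1-one)
Product: 13 helihumulone, via mono-methyl ether 12 (not isolated)
Conditions: 1 M aq. HCl, THF, 23 °C
Reagents that add atoms: water, O
Why: Acid-catalysed hydrolysis of the two vinylogous methyl esters (water adds to the protonated β-methoxy enone, methanol leaves), the C3 ether of the O-methylated β-triketone first (12), then the C5 ether; the C6 methoxy group is a tertiary alkyl ether next to carbonyls and cannot ionise, C6 is quaternary and cannot epimerise, and dilute acid at room temperature should leave the prenyl groups untouched.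

## Compound list

1 | 1,2,3,5-tetramethoxybenzene | COc1cc(OC)c(OC)c(OC)c1 | starting material
2 | 3-phenylpropanoyl chloride | O=C(Cl)CCc1ccccc1 | starting material
3 | 3-phenyl-1-(2,3,4,6-tetramethoxyphenyl)propan-1-one | COc1cc(OC)c(C(=O)CCc2ccccc2)c(OC)c1OC | intermediate (not isolated)
4 | 1-(2-hydroxy-3,4,6-trimethoxyphenyl)-3-phenylpropan-1-one | COc1cc(OC)c(C(=O)CCc2ccccc2)c(O)c1OC | intermediate
5 | 1-(3-bromo-6-hydroxy-2,4,5-trimethoxyphenyl)-3-phenylpropan-1-one | COc1c(Br)c(OC)c(C(=O)CCc2ccccc2)c(O)c1OC | intermediate
6 | tributyl(3-methylbut-2-en-1-yl)stannane | CCCC[Sn](CCCC)(CCCC)CC=C(C)C | starting material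
7 | 1-[2-hydroxy-3,4,6-trimethoxy-5-(3-methylbut-2-en-1-yl)phenyl]-3-phenylpropan-1-one | COc1c(CC=C(C)C)c(OC)c(C(=O)CCc2ccccc2)c(O)c1OC | intermediate
8 | 3-chloro-3-methylbut-1-yne | C#CC(C)(C)Cl | starting material
9 | 1-[3,4,6-trimethoxy-2-[(2-methylbut-3-yn-2-yl)oxy]-5-(3-methylbut-2-en-1-yl)phenyl]-3-phenylpropan-1-one | COc1c(CC=C(C)C)c(OC)c(C(=O)CCc2ccccc2)c(OC(C)(C)C#C)c1OC | intermediate
10 | 1-[3,4,6-trimethoxy-2-[(2-methylbut-3-en-2-yl)oxy]-5-(3-methylbut-2-en-1-yl)phenyl]-3-phenylpropan-1-one | COc1c(CC=C(C)C)c(OC)c(C(=O)CCc2ccccc2)c(OC(C)(C)C=C)c1OC | intermediate
11 | (6R)-3,5,6-trimethoxy-4,6-bis(3-methylbut-2-en-1-yl)-2-(3-phenylpropanoyl)cyclohexa-2,4-dien-1-one | CO[C@@]1(CC=C(C)C)C(=O)C(C(=O)CCc2ccccc2)=C(OC)C(CC=C(C)C)=C1OC | intermediate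
12 | (6R)-3-hydroxy-5,6-dimethoxy-4,6-bis(3-methylbut-2-en-1-yl)-2-(3-phenylpropanoyl)cyclohexa-2,4-dien-1-one | CO[C@@]1(CC=C(C)C)C(=O)C(C(=O)CCc2ccccc2)=C(O)C(CC=C(C)C)=C1OC | intermediate (not isolated)
13 | helihumulone, (6R)-3,5-dihydroxy-6-methoxy-4,6-bis(3-methylbut-2-en-1-yl)-2-(3-phenylpropanoyl)cyclohexa-2,4-dien-1-one | CO[C@@]1(CC=C(C)C)C(=O)C(C(=O)CCc2ccccc2)=C(O)C(CC=C(C)C)=C1O | target

## Step count and least certain steps

Total step count: 7. Longest linear sequence: 7 steps (from 1).

**Step 6 (key step, proposed new method).**
- What may go wrong:
  - Heterolysis of the tertiary allylic C–O bond on coordination, leading to loss of the allyl group, a [1,3] shift or attack at the para carbon.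
  - Non-productive chelation through the neighbouring C6' or C3' methoxy oxygen, giving poor facial selectivity.
  - One-electron oxidation of the very electron-rich arene by divalent copper.
  - Uncatalysed background rearrangement eroding the enantiomeric purity.
- Fallback (known chemistry), from 10 back to 13:
  - Thermal aromatic Claisen rearrangement of 10 (toluene, 80 °C) onto the blocked ortho carbon should give the racemic dienone F1.
  - Hydrolysis as in step 7 gives racemic helihumulone F2.
  - The acidic triketone is resolved by crystallization of its salt with the enantiomer of trans-cyclohexane-1,2-diamine that deposits the (R)-acid salt F3 (or by chromatography on a chiral stationary phase). Dilute acid then releases 13.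

**Step 4.**
- What may go wrong: the phenol is flanked on both sides and hydrogen-bonded to the ketone, so base-induced elimination of 8 may outrun O-alkylation.
- Fallback, from 7 directly to 10: Pd(PPh3)4 (zerovalent palladium)-catalysed decarboxylative O-allylation with tert-butyl (2-methylbut-3-en-2-yl) carbonate in THF at 0 °C. The phenoxide attacks the more substituted terminus of the π-prenyl complex, and 9 and step 5 are skipped. This makes no compound outside the list (F0).

**Step 3.**
- What may go wrong: slow oxidative addition at the doubly ortho-substituted, electron-rich bromide, with protodebromination; partial coupling at the tertiary allyl terminus.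
- Fallback, from 4 to 7 without bromide or tin: O-prenylation (1-bromo-3-methylbut-2-ene, K2CO3, acetone) gives the prenyl ether 1-[3,4,6-trimethoxy-2-[(3-methylbut-2-en-1-yl)oxy]phenyl]-3-phenylpropan-1-one F4. Heating in N,N-diethylaniline at 190 °C then effects a para-Claisen–Cope sequence (ortho shift to C3', Cope shift to C5', enolization) to 7.

**Step 7.**
- What may go wrong: acid-promoted closure of a prenyl group onto a neighbouring enol oxygen, or stalling after the first hydrolysis because the triketone enol deactivates the remaining vinylogous ester.
- Fallback, from 11 to 13 via 12: SN2 demethylation at the methyl carbon with LiI in ethyl acetate at 60 °C (the triketone enolate is the leaving group), then mild acidification. No water adds to the ring and no strong acid is present. This makes no compound outside the list (F0).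

**Step 1.**
- What may go wrong: self-acylation of 2 onto its own phenyl ring; cleavage of the wrong ortho methoxy group or of two methoxy groups.
- Fallback, from 1 to 4 with the two events separated:
  - Ortho-lithiation of 1 between two methoxy groups (n-BuLi, TMEDA, THF, 0 °C) and acylation with N-methoxy-N-methyl-3-phenylpropanamide gives 3, now isolated.
  - One chelation-controlled demethylation with BCl3 (1.1 equiv, CH2Cl2, −78 °C) gives 4.
  - This makes no compound outside the list (F0).

## Further compounds

F1 | step 6 | rac-3,5,6-trimethoxy-4,6-bis(3-methylbut-2-en-1-yl)-2-(3-phenylpropanoyl)cyclohexa-2,4-dien-1-one | COC1(CC=C(C)C)C(=O)C(C(=O)CCc2ccccc2)=C(OC)C(CC=C(C)C)=C1OC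
F2 | step 6 | rac-helihumulone | COC1(CC=C(C)C)C(=O)C(C(=O)CCc2ccccc2)=C(O)C(CC=C(C)C)=C1O
F3 | step 6 | salt of (R)-helihumulone with one enantiomer of trans-cyclohexane-1,2-diamine (diamine drawn without its configuration) | CO[C@@]1(CC=C(C)C)C(=O)C(C(=O)CCc2ccccc2)=C(O)C(CC=C(C)C)=C1O.NC1CCCCC1N
F0 | step 4 | none | none
F4 | step 3 | 1-[3,4,6-trimethoxy-2-[(3-methylbut-2-en-1-yl)oxy]phenyl]-3-phenylpropan-1-one | COc1cc(OC)c(C(=O)CCc2ccccc2)c(OCC=C(C)C)c1OC
F0 | step 7 | none | none
F0 | step 1 | none | none
A1 | alternative 1 | 1-[2,4,6-trihydroxy-3,5-bis(3-methylbut-2-en-1-yl)phenyl]-3-phenylpropan-1-one | CC(C)=CCc1c(O)c(CC=C(C)C)c(O)c(C(=O)CCc2ccccc2)c1O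
A2 | alternative 1 | (6R)-3,5,6-trihydroxy-4,6-bis(3-methylbut-2-en-1-yl)-2-(3-phenylpropanoyl)cyclohexa-2,4-dien-1-one | O[C@@]1(CC=C(C)C)C(=O)C(C(=O)CCc2ccccc2)=C(O)C(CC=C(C)C)=C1O
A3 | alternative 2 | 1-[2,4,6-trihydroxy-3-methoxy-5-(3-methylbut-2-en-1-yl)phenyl]-3-phenylpropan-1-one | COc1c(O)c(CC=C(C)C)c(O)c(C(=O)CCc2ccccc2)c1O
A4 | alternative 2 | 3,5-dihydroxy-4-methoxy-6,6-bis(3-methylbut-2-en-1-yl)-2-(3-phenylpropanoyl)cyclohexa-2,4-dien-1-one | COC1=C(O)C(CC=C(C)C)(CC=C(C)C)C(=O)C(C(=O)CCc2ccccc2)=C1O
A5 | alternative 3 | methyl (2R)-2-methoxy-2,4-bis(3-methylbut-2-en-1-yl)-3,5,7-trioxo-9-phenylnonanoate | COC(=O)[C@@](OC)(CC=C(C)C)C(=O)C(CC=C(C)C)C(=O)CC(=O)CCc1ccccc1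
A6 | alternative 3 | methyl (2R)-2-methoxy-7-methyl-2-(3-methylbut-2-en-1-yl)-3-oxooct-6-enoate | COC(=O)[C@@](OC)(CC=C(C)C)C(=O)CCC=C(C)C
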